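**Plan**

- The retrosynthesis cuts C5–C6, C7–C8 and C8–C8a of ring A: a Dötz benzannulation joins a chromium methoxycarbene on the ring C pyranone (carbene carbon = C5), a boryl ynol ether (C6 and C7) and one CO ligand (C8).
- The feature that allows this: ring A is a benzene with all six carbons substituted, C5, C6, C7 and C8 each carrying oxygen and only O7 free, and its C4a=C8a bond is the enone double bond of ring C.
- The ynol ether oxygen should end beside the CO-derived carbon, so it is made O7 (as a tert-butyl ether, the only non-methyl oxygen); boron marks C6 for later oxidation and methylation.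
- Ring C, already carrying ring B, is cut at C2–C3 and O1–C8a: a 4-pyranone from methyl 4-methoxyacetoacetate, DMF dimethyl acetal (which supplies C8a) and 4-methoxybenzoyl chloride. Its ester becomes the carbene through the acid chloride and pentacarbonylchromate.
- Forward order: ring C with ring B attached, then ring A; end game is C–B oxidation, double O-methylation and tert-butyl cleavage.
- Stereochemistry: none; the target is achiral.

Key step: step 8

Remark: ynamines and ynol ethers insert into metal–carbene bonds with the heteroatom-bearing carbon becoming the new carbene carbon, so the alkyne oxygen is taken to end at C7 and boron at C6. Flavone numbering (O1, C2–C4, C4a, C5–C8, C8a) is used for ring positions; enaminone 3 and diketone 5 equilibrate and are drawn without descriptors.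

**Route**

Step 1
Reactants: 1 methyl 4-methoxy-3-oxobutanoate; 2 N,N-dimethylformamide dimethyl acetal
Product: 3 methyl 2-[(dimethylamino)methylidene]-4-methoxy-3-oxobutanoate
Conditions: 2 (1.1 equiv), toluene, rt
Reagents that add atoms: none
Why: The amide acetal condenses at the only doubly activated methylene (between ketone and ester) to the push–pull enaminone, a standard enaminone formation that leaves the CH2OMe group as the single enolisable site for the next step.

Step 2
Reactants: 3 methyl 2-[(dimethylamino)methylidene]-4-methoxy-3-oxobutanoate; 4 4-methoxybenzoyl chloride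
Product: 6 methyl 5-methoxy-6-(4-methoxyphenyl)-4-oxo-4H-pyran-3-carboxylate, via C-aroylated enaminone 5 (not isolated)
Conditions: LiN(SiMe3)2 (2.2 equiv), THF, −78 °C; 4, −78 → 0 °C; 3 M HCl, rt
Reagents that add atoms: none
Why: LiN(SiMe3)2 deprotonates the CH2OMe carbon, the enolate is C-aroylated by 4 (Claisen-type acylation, the second equivalent of base being taken up by the acidic 1,3-diketone 5), and aqueous acid closes ring C by addition of the enol oxygen to the enaminone carbon with loss of dimethylamine, the established enaminone/acid chloride route to 4-pyranones.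

Step 3
Reactants: 6 methyl 5-methoxy-6-(4-methoxyphenyl)-4-oxo-4H-pyran-3-carboxylate
Product: 7 5-methoxy-6-(4-methoxyphenyl)-4-oxo-4H-pyran-3-carboxylic acid
Conditions: 6 M HCl, AcOH, 90 °C
Reagents that add atoms: water, O
Why: Acid-catalysed ester hydrolysis is chosen over saponification because hydroxide would add to the unsubstituted ring carbon next to oxygen and open the pyranone, whereas the methyl ethers and the non-enolisable vinylogous β-keto acid should be stable to hot aqueous HCl.

Step 4
Reactants: 7 5-methoxy-6-(4-methoxyphenyl)-4-oxo-4H-pyran-3-carboxylic acid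
Product: 8 5-methoxy-6-(4-methoxyphenyl)-4-oxo-4H-pyran-3-carbonyl chloride
Conditions: (COCl)2 (1.2 equiv), DMF (cat.), CH2Cl2, 0 °C → rt
Reagents that add atoms: oxalyl chloride, O=C(Cl)C(Cl)=O
Why: DMF-catalysed chlorination through the chloroiminium (Vilsmeier-type) intermediate converts the acid into the acid chloride under mild conditions, as for chromone-3-carboxylic acids, and the crude chloride is used at once.

Step 5
Reactants: 8 5-methoxy-6-(4-methoxyphenyl)-4-oxo-4H-pyran-3-carbonyl chloride; 9 hexacarbonylchromium, Cr(CO)6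
Product: 12 pentacarbonyl{methoxy[5-methoxy-6-(4-methoxyphenyl)-4-oxo-4H-pyran-3-yl]methylidene}chromium, via dipotassium pentacarbonylchromate 10 (not isolated), via potassium acylchromate 11 (not isolated)
Conditions: 9, C8K (2.1 equiv), THF, −78 °C → rt; 8, −78 → 0 °C; Me3OBF4, CH2Cl2, 0 °C
Reagents that add atoms: trimethyloxonium tetrafluoroborate, C[O+](C)C.F[B-](F)(F)F
Why: Semmelhack–Hegedus carbene synthesis: reduction of Cr(CO)6 gives the dianion 10 (chromium in the oxidation state minus two), which should be acylated at the metal by the acid chloride at −78 °C faster than it attacks the ring, and the hard Meerwein salt methylates the acylate oxygen of 11 to the zerovalent chromium Fischer carbene, so that no organolithium is ever exposed to the base-sensitive pyranone.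

Step 6
Reactants: 13 potassium tert-butoxide; 14 trichloroethylene
Product: 15 (E)-1,2-dichlorovinyl tert-butyl ether
Conditions: THF, 0 °C → rt
Reagents that add atoms: none
Why: tert-Butoxide eliminates HCl from trichloroethylene to dichloroacetylene and then adds across it in anti fashion, the known route to (E)-1,2-dichlorovinyl ethers.

Step 7
Reactants: 15 (E)-1,2-dichlorovinyl tert-butyl ether
Product: 18 2-(tert-butoxyethynyl)-4,4,5,5-tetramethyl-1,3,2-dioxaborolane, via lithium tert-butoxyacetylide 16 (not isolated), via lithium alkynylborate 17 (not isolated)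
Conditions: n-BuLi (2.2 equiv), Et2O, −78 → −40 °C; iPrOB(pin), −78 °C; HCl·Et2O (1.0 equiv), −78 °C → rt
Reagents that add atoms: 2-isopropoxy-4,4,5,5-tetramethyl-1,3,2-dioxaborolane, CC(C)OB1OC(C)(C)C(C)(C)O1
Why: n-BuLi deprotonates the vinyl C–H with loss of LiCl to the chloroalkyne and a second equivalent exchanges chlorine for lithium, the acetylide 16 adds to the isopropoxy boronate and one equivalent of anhydrous HCl collapses the ate complex 17 (standard alkynyl pinacol boronate synthesis), the product being kept below 30 °C and used without chromatography.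

Step 8
Reactants: 12 pentacarbonyl{methoxy[5-methoxy-6-(4-methoxyphenyl)-4-oxo-4H-pyran-3-yl]methylidene}chromium; 18 2-(tert-butoxyethynyl)-4,4,5,5-tetramethyl-1,3,2-dioxaborolane
Product: 20 7-tert-butoxy-8-hydroxy-3,5-dimethoxy-2-(4-methoxyphenyl)-6-(4,4,5,5-tetramethyl-1,3,2-dioxaborolan-2-yl)-4H-chromen-4-one, via tricarbonylchromium arene complex 19 (not isolated)
Conditions: 18 (2 equiv), THF (degassed), 45 °C; then air, MeCN, rt
Reagents that add atoms: none
Why: Proposed new method: thermal loss of one CO from the zerovalent chromium carbene 12 lets alkyne 18 insert into the Cr=C bond (C5–C6), a CO ligand then inserts into the new carbene (C7–C8) to give a chromium-bound dienylketene, and ring A closes by 6π-electrocyclisation of that ketene onto the pyranone carbon C8a (C8–C8a), followed by tautomerisation to the phenol, held as the Cr(CO)3 complex 19 until air releases 20. The closest known reactions are the Dötz benzannulations of alkenyl and heteroaryl alkoxycarbene complexes with alkynylboronates and with ynol ethers; a boryl ynol ether and a 4-pyranon-3-yl carbene have not been used. No stereocentre is formed. The step needs one regiochemistry, the oxygen-bearing alkyne carbon next to the CO-derived C8 and the boron-bearing carbon bonded to the carbene carbon, and the polarisation of the ynol ether should secure it: its nucleophilic β-carbon (the one carrying boron) attacks the electrophilic carbene carbon while the alkoxy group stabilises the new carbene centre that takes up CO, the sense in which ynamines, ynol ethers and stannyl alkynes insert. It also needs CO insertion to outrun cyclopentannulation, which chromium, the methoxy carbene and THF favour, and 45 °C should keep the tert-butyl ynol ether below the temperature at which it loses isobutene.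

Step 9
Reactants: 20 7-tert-butoxy-8-hydroxy-3,5-dimethoxy-2-(4-methoxyphenyl)-6-(4,4,5,5-tetramethyl-1,3,2-dioxaborolan-2-yl)-4H-chromen-4-one
Product: 21 7-tert-butoxy-6,8-dihydroxy-3,5-dimethoxy-2-(4-methoxyphenyl)-4H-chromen-4-one
Conditions: NaBO3·4H2O (3 equiv), THF/H2O 1:1, rt
Reagents that add atoms: sodium perborate tetrahydrate (NaBO3·4H2O, drawn as the peroxoborate dimer), [Na+].[Na+].O[B-]1(O)OO[B-](O)(O)OO1.O.O.O.O.O.O
Why: Peroxide adds to boron and the aryl group migrates to oxygen (boronate oxidation), after which the aryl borate hydrolyses to the C6 phenol; mild perborate is used directly on fresh 20 so that oxidation outruns protodeboronation of the doubly ortho-oxygenated boronate and the flavone is not exposed to strong base.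

Step 10
Reactants: 21 7-tert-butoxy-6,8-dihydroxy-3,5-dimethoxy-2-(4-methoxyphenyl)-4H-chromen-4-one
Product: 22 7-tert-butoxy-3,5,6,8-tetramethoxy-2-(4-methoxyphenyl)-4H-chromen-4-one
Conditions: MeI (5 equiv), K2CO3, DMF, rt, Ar
Reagents that add atoms: iodomethane, CI
Why: Williamson methylation of the two phenoxides (the only acidic sites) with the small electrophile MeI should tolerate the flanking tert-butoxy group, and argon keeps the electron-rich diphenol from air oxidation.

Step 11
Reactants: 22 7-tert-butoxy-3,5,6,8-tetramethoxy-2-(4-methoxyphenyl)-4H-chromen-4-one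
Product: 23 7-hydroxy-3,5,6,8-tetramethoxy-2-(4-methoxyphenyl)-4H-chromen-4-one (CNP0495887.0)
Conditions: CF3CO2H/CH2Cl2 1:4, 0 °C → rt
Reagents that add atoms: none
Why: Protonation of the aryl tert-butyl ether and loss of the tert-butyl cation as isobutene (acidolysis) frees O7 while all five methyl ethers, including the peri 5-OMe that only Lewis acids cleave, stay in place, and the fully substituted ring A offers no site for tert-butylation.

**Compound list**

1 | methyl 4-methoxy-3-oxobutanoate | COCC(=O)CC(=O)OC | starting material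
2 | N,N-dimethylformamide dimethyl acetal | COC(OC)N(C)C | starting material
3 | methyl 2-[(dimethylamino)methylidene]-4-methoxy-3-oxobutanoate | COCC(=O)C(=CN(C)C)C(=O)OC | intermediate
4 | 4-methoxybenzoyl chloride | COc1ccc(C(Cl)=O)cc1 | starting material
5 | methyl 2-[(dimethylamino)methylidene]-4-methoxy-5-(4-methoxyphenyl)-3,5-dioxopentanoate (racemic, enolised) | COC(=O)C(=CN(C)C)C(=O)C(OC)C(=O)c1ccc(OC)cc1 | intermediate
6 | methyl 5-methoxy-6-(4-methoxyphenyl)-4-oxo-4H-pyran-3-carboxylate | COC(=O)c1coc(-c2ccc(OC)cc2)c(OC)c1=O | intermediate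
7 | 5-methoxy-6-(4-methoxyphenyl)-4-oxo-4H-pyran-3-carboxylic acid | COc1ccc(-c2occ(C(=O)O)c(=O)c2OC)cc1 | intermediate
8 | 5-methoxy-6-(4-methoxyphenyl)-4-oxo-4H-pyran-3-carbonyl chloride | COc1ccc(-c2occ(C(Cl)=O)c(=O)c2OC)cc1 | intermediate
9 | hexacarbonylchromium, Cr(CO)6 | O=C=[Cr](=C=O)(=C=O)(=C=O)(=C=O)=C=O | starting material
10 | dipotassium pentacarbonylchromate, K2[Cr(CO)5] | [K+].[K+].O=C=[Cr-2](=C=O)(=C=O)(=C=O)=C=O | intermediate
11 | potassium pentacarbonyl[5-methoxy-6-(4-methoxyphenyl)-4-oxo-4H-pyran-3-carbonyl]chromate | [K+].[O-]C(c1coc(-c2ccc(OC)cc2)c(OC)c1=O)=[Cr](=C=O)(=C=O)(=C=O)(=C=O)=C=O | intermediate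
12 | pentacarbonyl{methoxy[5-methoxy-6-(4-methoxyphenyl)-4-oxo-4H-pyran-3-yl]methylidene}chromium | COC(c1coc(-c2ccc(OC)cc2)c(OC)c1=O)=[Cr](=C=O)(=C=O)(=C=O)(=C=O)=C=O | intermediate
13 | potassium tert-butoxide | CC(C)(C)[O-].[K+] | starting material
14 | trichloroethylene | ClC=C(Cl)Cl | starting material
15 | (E)-1,2-dichlorovinyl tert-butyl ether | Cl/C=C(/Cl)OC(C)(C)C | intermediate
16 | lithium tert-butoxyacetylide | [Li]C#COC(C)(C)C | intermediate
17 | lithium (tert-butoxyethynyl)(isopropoxy)(pinacolato)borate | [Li+].CC(C)O[B-]1(C#COC(C)(C)C)OC(C)(C)C(C)(C)O1 | intermediate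
18 | 2-(tert-butoxyethynyl)-4,4,5,5-tetramethyl-1,3,2-dioxaborolane | CC(C)(C)OC#CB1OC(C)(C)C(C)(C)O1 | intermediate
19 | tricarbonylchromium complex of 20, η6-bound through ring A (hapto bond not drawn) | COc1ccc(-c2oc3c(O)c(OC(C)(C)C)c(B4OC(C)(C)C(C)(C)O4)c(OC)c3c(=O)c2OC)cc1.O=C=[Cr](=C=O)=C=O | intermediate
20 | 7-tert-butoxy-8-hydroxy-3,5-dimethoxy-2-(4-methoxyphenyl)-6-(4,4,5,5-tetramethyl-1,3,2-dioxaborolan-2-yl)-4H-chromen-4-one | COc1ccc(-c2oc3c(O)c(OC(C)(C)C)c(B4OC(C)(C)C(C)(C)O4)c(OC)c3c(=O)c2OC)cc1 | intermediate
21 | 7-tert-butoxy-6,8-dihydroxy-3,5-dimethoxy-2-(4-methoxyphenyl)-4H-chromen-4-one | COc1ccc(-c2oc3c(O)c(OC(C)(C)C)c(O)c(OC)c3c(=O)c2OC)cc1 | intermediate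
22 | 7-tert-butoxy-3,5,6,8-tetramethoxy-2-(4-methoxyphenyl)-4H-chromen-4-one | COc1ccc(-c2oc3c(OC)c(OC(C)(C)C)c(OC)c(OC)c3c(=O)c2OC)cc1 | intermediate
23 | 7-hydroxy-3,5,6,8-tetramethoxy-2-(4-methoxyphenyl)-4H-chromen-4-one | COc1ccc(-c2oc3c(OC)c(O)c(OC)c(OC)c3c(=O)c2OC)cc1 | target

**Step count and risks**

Total steps: 11. Longest linear sequence: 9 (steps 1–5, then 8–11); the alkyne arm (steps 6–7) joins at step 8.

Steps most likely to fail:

1. Step 8. The alkyne insertion may halt at the alkoxy-stabilised alkenylcarbene without CO uptake, boron may be lost, or the steric demand of the pinacol boronate (which in alkyl- and aryl-substituted alkynylboronates places boron beside the phenol) may divert part of the insertion to the reverse regiochemistry. The fallback leaves boron out and uses known chemistry. Lithium tert-butoxyacetylide 16 is quenched with water to tert-butoxyethyne F1. Carbene complex 12 is benzannulated with this terminal ynol ether (THF, 45 °C, then air), a Dötz reaction in which size and polarity both place the alkoxy carbon next to the CO-derived carbon, to give 7-tert-butoxy-8-hydroxy-3,5-dimethoxy-2-(4-methoxyphenyl)-4H-chromen-4-one F2. MeI/K2CO3 in DMF gives 7-tert-butoxy-3,5,8-trimethoxy-2-(4-methoxyphenyl)-4H-chromen-4-one F3. N-Bromosuccinimide in MeCN brominates C6, the only free position of ring A, to 6-bromo-7-tert-butoxy-3,5,8-trimethoxy-2-(4-methoxyphenyl)-4H-chromen-4-one F4. CuBr/NaOMe in MeOH–DMF at 110 °C (Ullmann-type methoxylation) converts the bromide into 22, where the route is rejoined.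

2. Step 5. Electron transfer from the chromate dianion to the pyranone, or its conjugate addition at the unsubstituted ring carbon, may compete with acylation at the acid chloride. The fallback is the classical Fischer route from an organometallic and sets out from acid 7. Iododecarboxylation with N-iodosuccinimide and LiOAc in MeCN/H2O (Hunsdiecker-type ipso substitution) gives 5-iodo-3-methoxy-2-(4-methoxyphenyl)-4H-pyran-4-one F5. Iodine–magnesium exchange with iPrMgCl·LiCl in THF at −40 °C gives chloro[5-methoxy-6-(4-methoxyphenyl)-4-oxo-4H-pyran-3-yl]magnesium F6. Addition to Cr(CO)6 (−40 → 0 °C) gives the chloromagnesium acylchromate F7, and O-methylation with Me3OBF4 in CH2Cl2 returns to carbene complex 12.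

3. Step 7. The push–pull boryl ynol ether may hydrolyse at the C–B bond or lose isobutene by retro-ene reaction during the acidic quench and isolation. The fallback replaces boron by tin as the C6 placeholder and sets out from lithium tert-butoxyacetylide 16. Trapping with Bu3SnCl gives tributyl(tert-butoxyethynyl)stannane F8, a robust class of ynol ether. Benzannulation with 12 (THF, 45 °C, then air; alkynylstannanes are established Dötz partners that place tin next to the carbene-derived carbon) gives 7-tert-butoxy-8-hydroxy-3,5-dimethoxy-2-(4-methoxyphenyl)-6-(tributylstannyl)-4H-chromen-4-one F9. I2 in CH2Cl2 at 0 °C (ipso-iododestannylation) gives 7-tert-butoxy-8-hydroxy-6-iodo-3,5-dimethoxy-2-(4-methoxyphenyl)-4H-chromen-4-one F10. MeI/K2CO3 gives 7-tert-butoxy-6-iodo-3,5,8-trimethoxy-2-(4-methoxyphenyl)-4H-chromen-4-one F11, and CuI/NaOMe in MeOH–DMF at 110 °C leads to 22, where the route is rejoined.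

Further compounds
F1 | step 8 | tert-butoxyethyne | C#COC(C)(C)C
F2 | step 8 | 7-tert-butoxy-8-hydroxy-3,5-dimethoxy-2-(4-methoxyphenyl)-4H-chromen-4-one | COc1ccc(-c2oc3c(O)c(OC(C)(C)C)cc(OC)c3c(=O)c2OC)cc1
F3 | step 8 | 7-tert-butoxy-3,5,8-trimethoxy-2-(4-methoxyphenyl)-4H-chromen-4-one | COc1ccc(-c2oc3c(OC)c(OC(C)(C)C)cc(OC)c3c(=O)c2OC)cc1
F4 | step 8 | 6-bromo-7-tert-butoxy-3,5,8-trimethoxy-2-(4-methoxyphenyl)-4H-chromen-4-one | COc1ccc(-c2oc3c(OC)c(OC(C)(C)C)c(Br)c(OC)c3c(=O)c2OC)cc1
F5 | step 5 | 5-iodo-3-methoxy-2-(4-methoxyphenyl)-4H-pyran-4-one | COc1ccc(-c2occ(I)c(=O)c2OC)cc1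
F6 | step 5 | chloro[5-methoxy-6-(4-methoxyphenyl)-4-oxo-4H-pyran-3-yl]magnesium | COc1ccc(-c2occ([Mg]Cl)c(=O)c2OC)cc1
F7 | step 5 | chloromagnesium pentacarbonyl[5-methoxy-6-(4-methoxyphenyl)-4-oxo-4H-pyran-3-carbonyl]chromate | Cl[Mg+].[O-]C(c1coc(-c2ccc(OC)cc2)c(OC)c1=O)=[Cr](=C=O)(=C=O)(=C=O)(=C=O)=C=O
F8 | step 7 | tributyl(tert-butoxyethynyl)stannane | CCCC[Sn](CCCC)(CCCC)C#COC(C)(C)C
F9 | step 7 | 7-tert-butoxy-8-hydroxy-3,5-dimethoxy-2-(4-methoxyphenyl)-6-(tributylstannyl)-4H-chromen-4-one | CCCC[Sn](CCCC)(CCCC)c1c(OC)c2c(=O)c(OC)c(-c3ccc(OC)cc3)oc2c(O)c1OC(C)(C)C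
F10 | step 7 | 7-tert-butoxy-8-hydroxy-6-iodo-3,5-dimethoxy-2-(4-methoxyphenyl)-4H-chromen-4-one | COc1ccc(-c2oc3c(O)c(OC(C)(C)C)c(I)c(OC)c3c(=O)c2OC)cc1
F11 | step 7 | 7-tert-butoxy-6-iodo-3,5,8-trimethoxy-2-(4-methoxyphenyl)-4H-chromen-4-one | COc1ccc(-c2oc3c(OC)c(OC(C)(C)C)c(I)c(OC)c3c(=O)c2OC)cc1
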